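## Structural features

The target is a 1,4-benzodioxane neolignan in which ring A, a benzene ring with a methoxy group at C3' and an (E)-propenal chain at C1', is fused through the adjacent oxygens O4' and O5' to a six-membered dioxane ring. The two sp3 carbons of that ring are C7, which is benzylic, bound to O5' and carries ring C (3,4-dihydroxy-5-methoxyphenyl), and C8, which is bound to O4' and carries the hydroxymethyl carbon C9. C7 and C8 are neighbouring stereocentres, both R, so ring C and the hydroxymethyl group are trans across the C7–C8 bond. The fragile functions are the enal (open to conjugate addition and to any hydrogenation), the free catechol of ring C (readily oxidised as a phenoxide) and the C7–O5' bond, a benzylic aryl ether with a para oxygen on ring C that can ionise under strong acid and so epimerise C7. The real difficulty is twofold: the two ring A oxygens differ only in their neighbours (methoxy on one side, hydrogen on the other) yet each must be joined to the correct carbon, and the trans (7R,8R) pair must be made as one enantiomer. The key step exploits the fact that C4', the carbon bearing O4', lies para to C1' and hence para to a carbonyl-level carbon: C4' can enter as an electrophilic C–Br carbon, O4' as the oxygen of a C7–C8 epoxide, and O5' as a phenoxide that opens this epoxide at benzylic C7. Since only C7 is inverted in that sequence, a cis-epoxide of (7S,8R) configuration maps onto the trans (7R,8R) dioxane, and the regiochemistry is decided by where bromine and hydroxyl sit on ring A, not by telling two phenols apart.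

## Logic of the disconnections

14 to 13. The bonds cut are the three O–CH2Ph bonds that mask the two ring C phenols and O9. They are cut last because a free catechol and a free alcohol next to C8 would not pass the basic, oxidising and organometallic steps before. The gain is a fully etherified, oxidation-resistant 13. The forward step must remove all three ethers without hydrogenating the C7'=C8' bond of the side chain (C7' being the carbon on ring A) and without ionising the C7–O5' bond, which points to a low-temperature Lewis acid cleavage with a cation trap.

13 to 12. The C7'=C8' double bond is cut, which removes two carbons and returns the side chain to the aryl aldehyde of 12. The cut is placed here because the formyl group on C1' is the acceptor that makes C4' electrophilic in the annulation, whereas an enal would not survive hot carbonate. The gain is that the most base-sensitive function is absent until the ring exists. The forward olefination must be E-selective and must stop after one two-carbon extension.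

12 to 8 and 10 (through 11). The C7–O5' and O4'–C4' bonds are cut, which opens the dioxane ring and divides the molecule into two halves of similar size. The regiochemistry is then written into 10 (hydroxyl on C5', bromine on C4') and the configuration into 8, so neither has to be controlled during the union. The gain is one ring and both hetero-bonds in one operation. The forward step must open 8 at C7 only, with clean inversion, and must then close the C8 alkoxide of 11 onto the hindered C4'–Br carbon.

10 to 9. One O–CH3 bond is restored. Because 9 is symmetric, cleavage of either methoxy group gives the same phenol, and 9 is purchasable. The demand is that cleavage stops at the mono-phenol and spares the formyl group and the C–Br bond.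

8 to 7. Both C–O bonds of the oxirane are cut. C7 and C8 are thereby traced to one catalytic oxygen transfer onto a flat, achiral Z-alkene, which is simpler than building the two centres separately. The forward step must select one alkene face, keep the cis geometry, and leave an electron-rich benzylic epoxide unopened.

7 to 6. The two C–H bonds across C7–C8 are removed, giving the alkyne. A syn semihydrogenation fixes the Z geometry more securely than a Z-selective olefination would. The demand is that reduction stops at the alkene and leaves benzylic and allylic C–O bonds alone.

6 to 3 and 4 (through 5). The C8–C9 bond is cut. 4 brings in C9 with O9 already benzylated, so no step is spent on protecting O9 and no silyl group ends up beside the future C8 alkoxide. The forward step needs clean C-alkylation of acetylide 5.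

3 to 2. The C7≡C8 bond is cut back to the formyl carbon of 2, C8 coming from a one-carbon reagent. The aldehyde is the oxidation level at which ring C is purchasable. The demand is a homologation mild enough for the benzyl ethers.

2 to 1. The two O–CH2Ph bonds on ring C are cut, leading to purchasable 1. Benzyl is chosen so that ring C and O9 carry the same group and one operation clears all three. The forward step needs complete double alkylation.

## Other disconnections considered

Alternative 1: The cut goes through C7–C8 and through the bond from C7 to ring C, so C7 is brought in as a one-carbon unit on boron.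
- Forward key step: the α-aryloxy boronic ester A2 (C8 already carrying O4' of ring A, C9 as its benzyl ether, and a C2-symmetric dicyclohexylethanediol on boron) would be treated with dichloromethyllithium A4. ZnCl2 would promote migration of C8 from boron to the new carbon with loss of one chloride. The ring C Grignard reagent A3 would then add to boron and displace the second chloride in a second 1,2-shift, giving A1 without closing a ring. Oxidation of the C–B bond with retention, closure of the new C7 hydroxyl onto the C5' bromide, acetal hydrolysis, olefination and deprotection would follow.
- In its favour: the assembly is convergent, and C7 is set by the diol on boron through stereospecific migrations, so no external nucleophile has to attack an ionisable benzylic carbon. On this mechanistic point the alternative is the better. In freedom to reach either relative configuration it is at least the equal.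
- Against it here: A2 is itself a stereodefined α-aryloxy boronic ester that needs a preceding homologation cycle, the chiral diol is stoichiometric and the carbenoid chemistry is cryogenic. In A1 the aryloxy group on C8 sits β to boron, an arrangement prone to β-elimination, most of all at the ate-complex stage with ZnCl2 present, which would erase both stereocentres. The C–Br bond of ring A must also pass a Grignard reagent untouched. The later ring closure is at C5', meta to the carbonyl-level carbon, so it has no SNAr assistance and rests on CuI or Pd(OAc)2/phosphine catalysis alone, whereas the chosen plan arylates at the para-activated C4'.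
- Comparison: both plans arrive at the same dioxane aldehyde level, but this one needs about four operations after its key step before the ring exists and about three more steps overall, so it is inferior in step economy.

Alternative 2: The cut goes through C7–C8 and C8–O4'. C8 and C9 come from ethyl diazoacetate A7, and C7 is the acetal carbon of the 2-aryl-1,3-benzodioxole A6, in which the formyl carbon of 2 bridges O4' and O5' of ring A.
- Forward key step: a Lewis acid such as SnCl4, or a chiral Brønsted acid, would ionise the acetal to an O5'-stabilised oxocarbenium ion at C7. A7 would add through carbon to form C7–C8, and the released O4' phenoxide would displace N2 from C8, enlarging the five-membered ring to the dioxane of A5.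
- In its favour: it is the shortest approach, uses 2 directly and needs neither halogen nor epoxide. The regiochemistry is biased the right way, because O4', para to the ester, is the better leaving phenoxide and O5' the better donor to the cation. The trans relation is self-correcting, since C8 of A5 is α to an ester and can equilibrate to the more stable diastereomer. On diastereocontrol it is the equal of the chosen plan, and on step economy the better: about seven steps overall, with reduction of both esters and selective MnO2 oxidation of the benzylic alcohol leading into the same last two operations with one benzyl ether fewer.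
- Against it here: the absolute configuration would have to be induced in the addition of A7 to a planar, diaryl-substituted oxocarbenium ion, for which this substrate class offers no firm basis. The plan is credible as a racemic, trans-selective synthesis but speculative for a single enantiomer. The diazonium intermediate, with an electron-rich aryl group on the neighbouring C7, also invites 1,2-aryl or hydride shift in competition with ring closure.
- Comparison: the chosen plan is longer but takes both centres from a catalytic epoxidation of an established substrate class followed by a stereospecific substitution, which is decisive for a single-enantiomer target.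

Alternative 3: Only the C8–O4' bond is cut in the key step, C7–O5' having been made earlier.
- Forward key step: the precursor A9 carries ring A on O5' at C7, a free phenol at O4' and a terminal C8–C9 epoxide. With K2CO3 the O4' phenoxide would open that epoxide at C8 in a 6-exo-tet closure with inversion, forming the dioxane ring of A8 and setting the C9 hydroxyl free. A9 would come from the trans-epoxy alcohol A10 (Ti(OiPr)4, L-(+)-diethyl tartrate, tert-butyl hydroperoxide), opened at C7 by the phenol A11 whose O4' is masked as an allyl ether. Sulfonylation of the primary hydroxyl, base-induced formation of the terminal epoxide and removal of the allyl group would follow.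
- In its favour: the chirality comes from a Ti(OiPr)4/tartrate epoxidation of an E-allylic alcohol, which is concerted and cannot leak to the other epoxide geometry, so in security of absolute configuration this alternative is the better. The ring closure needs no metal and no aryl halide and follows the familiar course from glycidyl aryl ethers to 2-hydroxymethyl-1,4-benzodioxanes, which is equal or better. O9 never needs a protecting group. The intermolecular phenoxide opening at benzylic C7 with inversion is common to both plans and is a point of equality, although the free hydroxyl of A10 adds the risk of Payne rearrangement under base.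
- Against it here: the two catechol oxygens of ring A must be told apart by selective protection to reach A11, a problem the chosen plan removes by placing bromine on C4'. Two successive inversions (C7, then C8) must both be clean. The closure has to occur at the more hindered carbon of the terminal epoxide, with 7-endo attack at C9 as competitor. The detour through diol, sulfonate and unmasking costs about two to three steps more.
- Comparison: both reach the same trans-dioxane aldehyde. The choice is between a shorter route that depends on a (salen)MnCl-catalysed epoxidation and an aryl C–O closure, and a longer one that depends only on classical SN2 chemistry.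

Key step: step 7

Remark: atom labels follow lignan usage (C7, C8, C9 for the three-carbon unit on ring C; primed locants for ring A and its side chain), and 1, 4, 9 and the reagents written over the arrows are taken to be purchasable.

## Route

Step 1
Reactants: 1 5-hydroxyvanillin (3,4-dihydroxy-5-methoxybenzaldehyde)
Product: 2 3,4-bis(benzyloxy)-5-methoxybenzaldehyde
Conditions: BnBr, K2CO3, DMF, 60 °C
Reagents that add atoms: benzyl bromide, BrCc1ccccc1
Why: Double Williamson ether synthesis in which both catechol phenoxides displace bromide from the benzylic halide while the aldehyde is inert to carbonate; benzyl is chosen because it should survive organolithium, hypochlorite and hot carbonate and can later be removed together with the O9 benzyl group.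

Step 2
Reactants: 2 3,4-bis(benzyloxy)-5-methoxybenzaldehyde
Product: 3 1,2-bis(benzyloxy)-5-ethynyl-3-methoxybenzene
Conditions: dimethyl (1-diazo-2-oxopropyl)phosphonate, K2CO3, MeOH/THF, 0 °C to rt
Reagents that add atoms: dimethyl (1-diazo-2-oxopropyl)phosphonate (Ohira–Bestmann reagent), CC(=O)C(=[N+]=[N-])P(=O)(OC)OC
Why: Ohira–Bestmann variant of the Seyferth–Gilbert homologation: methanolysis of the acetyl group releases the diazomethylphosphonate anion, which olefinates the non-enolisable aryl aldehyde, and loss of N2 with a 1,2-hydrogen shift should give the terminal alkyne under conditions mild enough for the benzyl ethers.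

Step 3
Reactants: 3 1,2-bis(benzyloxy)-5-ethynyl-3-methoxybenzene; 4 benzyl chloromethyl ether
Product: 6 1,2-bis(benzyloxy)-5-[3-(benzyloxy)prop-1-yn-1-yl]-3-methoxybenzene, via lithium acetylide 5 (not isolated)
Conditions: n-BuLi, THF, −78 °C; then 4, −78 °C to rt
Reagents that add atoms: none
Why: Deprotonation of the terminal alkyne and C-alkylation of the acetylide by the highly electrophilic α-chloro ether (SN2-type substitution); C9 is installed already carrying its oxygen as a benzyl ether, so no separate protection is needed.

Step 4
Reactants: 6 1,2-bis(benzyloxy)-5-[3-(benzyloxy)prop-1-yn-1-yl]-3-methoxybenzene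
Product: 7 1,2-bis(benzyloxy)-5-[(Z)-3-(benzyloxy)prop-1-en-1-yl]-3-methoxybenzene
Conditions: H2 (1 atm), Pd/CaCO3 poisoned with Pb(OAc)2 (Lindlar catalyst), quinoline, EtOAc, rt
Reagents that add atoms: none
Why: Lindlar semihydrogenation: syn delivery of hydrogen on the Pb(OAc)2-poisoned Pd/CaCO3 surface should give the Z-alkene only, and quinoline suppresses over-reduction and hydrogenolysis of the benzylic and allylic C–O bonds.

Step 5
Reactants: 7 1,2-bis(benzyloxy)-5-[(Z)-3-(benzyloxy)prop-1-en-1-yl]-3-methoxybenzene
Product: 8 (2R,3S)-2-[(benzyloxy)methyl]-3-[3,4-bis(benzyloxy)-5-methoxyphenyl]oxirane (cis; 7S,8R in lignan numbering)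
Conditions: (S,S)-[N,N'-bis(3,5-di-tert-butylsalicylidene)-1,2-cyclohexanediaminato]MnCl (cat.), 4-phenylpyridine N-oxide, aqueous NaOCl buffered to pH 11.3, CH2Cl2, 0 °C
Reagents that add atoms: sodium hypochlorite, [Na+].[O-]Cl
Why: Jacobsen–Katsuki epoxidation of a cis-disubstituted aryl alkene, the substrate class for which the salen oxo-manganese species (pentavalent manganese) is most selective; the (S,S) ligand should direct oxygen transfer to the face that gives the (7S,8R) cis-epoxide, by analogy with the sense known for cis-β-alkylstyrenes, and both stereocentres are set here. The N-oxide ligand and the low temperature limit bond rotation in the radical-type intermediate that leads to trans-epoxide, and the basic two-phase medium protects the acid-labile epoxide.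

Step 6
Reactants: 9 4-bromo-3,5-dimethoxybenzaldehyde
Product: 10 4-bromo-3-hydroxy-5-methoxybenzaldehyde
Conditions: BBr3 (limiting amount), CH2Cl2, −78 to 0 °C; then H2O
Reagents that add atoms: none
Why: Lewis acid ether cleavage: BBr3 coordinates a methoxy oxygen and bromide removes the methyl group by SN2; the two methoxy groups of 9 are equivalent, so either cleavage gives 10, and limiting the reagent and the temperature should favour the mono-phenol. Unchanged 9 and over-cleaved diol differ enough from 10 in acidity and polarity to be separated, and 9 can be recycled.

Step 7
Reactants: 8 (2R,3S)-2-[(benzyloxy)methyl]-3-[3,4-bis(benzyloxy)-5-methoxyphenyl]oxirane; 10 4-bromo-3-hydroxy-5-methoxybenzaldehyde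
Product: 12 (2R,3R)-3-[3,4-bis(benzyloxy)-5-methoxyphenyl]-2-[(benzyloxy)methyl]-8-methoxy-2,3-dihydro-1,4-benzodioxine-6-carbaldehyde, via ring-opened bromo alcohol 11 (not isolated)
Conditions: Cs2CO3, DMF, 80 °C, argon; then CuI (cat.), 1,10-phenanthroline, 110 °C, same flask
Reagents that add atoms: none
Why: Cs2CO3 converts 10 into its phenoxide (O5'), which attacks the oxirane of 8 at the benzylic carbon C7 from the side opposite to the epoxide oxygen (SN2, inversion) and so forms the C7–O5' bond and the C8 alkoxide of 11. That alkoxide lies next to the C4'–Br bond and closes the dioxane ring by intramolecular O-arylation, as an addition–elimination at C4' assisted by the para formyl group or, more dependably for a bromide flanked by two oxygen substituents, as an Ullmann-type C–O coupling at monovalent copper; CuI and 1,10-phenanthroline are therefore added only after the opening is complete, so that intermolecular diaryl ether formation from 10 cannot compete. The closest known reaction type is the one-pot base- or copper-mediated annulation of 2-halophenols with epoxides to 2,3-dihydro-1,4-benzodioxines, and its first half corresponds to the familiar benzylic opening of 3-arylglycidyl ethers by phenoxides. The one ring that closes is six-membered and forms by attack of O4' on the sp2 carbon C4' (formally 6-exo-trig with respect to the C3'–C4' bond of the arene, or reductive elimination from a seven-membered aryl–Cu–alkoxide metallacycle); the competing Smiles-type ipso attack at C5' would need a spiro five-membered intermediate at a carbon meta to the formyl group and should not intervene. No new stereocentre is created: C7 is inverted stereospecifically and C8 keeps its configuration, so the (7S,8R) cis-epoxide should be translated into the (7R,8R) trans-dioxane under pure substrate control. The step needs regioselection between C7 and C8, which is secured by benzylic activation of C7 by ring C together with inductive deactivation of C8 by the neighbouring C9–O bond, and it needs a clean SN2 course, which is secured by an aprotic basic medium free of Lewis acid during the opening so that the electron-rich benzylic C–O bond does not ionise. The benzyl ether on O9 cannot migrate to the C8 alkoxide as a silyl ether could, and the formyl group is left free because it is what polarises C4'.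

Step 8
Reactants: 12 (2R,3R)-3-[3,4-bis(benzyloxy)-5-methoxyphenyl]-2-[(benzyloxy)methyl]-8-methoxy-2,3-dihydro-1,4-benzodioxine-6-carbaldehyde
Product: 13 (E)-3-{(2R,3R)-3-[3,4-bis(benzyloxy)-5-methoxyphenyl]-2-[(benzyloxy)methyl]-8-methoxy-2,3-dihydro-1,4-benzodioxin-6-yl}prop-2-enal
Conditions: Ph3P=CHCHO (slight excess), toluene, 80 °C
Reagents that add atoms: (triphenylphosphoranylidene)acetaldehyde, O=CC=P(c1ccccc1)(c1ccccc1)c1ccccc1
Why: Wittig olefination with a formyl-stabilised ylide, which should give the E-enal; only a small excess of ylide at moderate temperature is used so that the less electrophilic vinylogous aldehyde of 13 is not homologated again.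

Step 9
Reactants: 13 (E)-3-{(2R,3R)-3-[3,4-bis(benzyloxy)-5-methoxyphenyl]-2-[(benzyloxy)methyl]-8-methoxy-2,3-dihydro-1,4-benzodioxin-6-yl}prop-2-enal
Product: 14 (E)-3-[(2R,3R)-3-(3,4-dihydroxy-5-methoxyphenyl)-2-(hydroxymethyl)-8-methoxy-2,3-dihydro-1,4-benzodioxin-6-yl]prop-2-enal
Conditions: BCl3, pentamethylbenzene, CH2Cl2, −78 to −40 °C; then H2O
Reagents that add atoms: none
Why: Lewis acid debenzylation with a non-basic cation scavenger: BCl3 activates the ether oxygens and the benzyl cations are trapped irreversibly by pentamethylbenzene through Friedel–Crafts alkylation, so the electron-rich rings are not benzylated. The low temperature is chosen so that the alkene (which rules out hydrogenolysis), the aryl methyl ethers and the benzylic C7–O5' bond should survive, the aldehyde being complexed only reversibly.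

## Compound list

1 | 5-hydroxyvanillin (3,4-dihydroxy-5-methoxybenzaldehyde) | COc1cc(C=O)cc(O)c1O | starting material
2 | 3,4-bis(benzyloxy)-5-methoxybenzaldehyde | COc1cc(C=O)cc(OCc2ccccc2)c1OCc1ccccc1 | intermediate
3 | 1,2-bis(benzyloxy)-5-ethynyl-3-methoxybenzene | COc1cc(C#C)cc(OCc2ccccc2)c1OCc1ccccc1 | intermediate
4 | benzyl chloromethyl ether | ClCOCc1ccccc1 | starting material
5 | lithium [3,4-bis(benzyloxy)-5-methoxyphenyl]acetylide (formed in the flask) | COc1cc(C#C[Li])cc(OCc2ccccc2)c1OCc1ccccc1 | intermediate
6 | 1,2-bis(benzyloxy)-5-[3-(benzyloxy)prop-1-yn-1-yl]-3-methoxybenzene | COc1cc(C#CCOCc2ccccc2)cc(OCc2ccccc2)c1OCc1ccccc1 | intermediate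
7 | 1,2-bis(benzyloxy)-5-[(Z)-3-(benzyloxy)prop-1-en-1-yl]-3-methoxybenzene | COc1cc(/C=C\COCc2ccccc2)cc(OCc2ccccc2)c1OCc1ccccc1 | intermediate
8 | (2R,3S)-2-[(benzyloxy)methyl]-3-[3,4-bis(benzyloxy)-5-methoxyphenyl]oxirane (cis-epoxide) | COc1cc([C@@H]2O[C@@H]2COCc2ccccc2)cc(OCc2ccccc2)c1OCc1ccccc1 | intermediate
9 | 4-bromo-3,5-dimethoxybenzaldehyde | COc1cc(C=O)cc(OC)c1Br | starting material
10 | 4-bromo-3-hydroxy-5-methoxybenzaldehyde | COc1cc(C=O)cc(O)c1Br | intermediate
11 | 4-bromo-3-{(1R,2R)-3-(benzyloxy)-1-[3,4-bis(benzyloxy)-5-methoxyphenyl]-2-hydroxypropoxy}-5-methoxybenzaldehyde (formed in the flask) | COc1cc([C@@H](Oc2cc(C=O)cc(OC)c2Br)[C@H](O)COCc2ccccc2)cc(OCc2ccccc2)c1OCc1ccccc1 | intermediate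
12 | (2R,3R)-3-[3,4-bis(benzyloxy)-5-methoxyphenyl]-2-[(benzyloxy)methyl]-8-methoxy-2,3-dihydro-1,4-benzodioxine-6-carbaldehyde | COc1cc([C@H]2Oc3cc(C=O)cc(OC)c3O[C@@H]2COCc2ccccc2)cc(OCc2ccccc2)c1OCc1ccccc1 | intermediate
13 | (E)-3-{(2R,3R)-3-[3,4-bis(benzyloxy)-5-methoxyphenyl]-2-[(benzyloxy)methyl]-8-methoxy-2,3-dihydro-1,4-benzodioxin-6-yl}prop-2-enal | COc1cc([C@H]2Oc3cc(/C=C/C=O)cc(OC)c3O[C@@H]2COCc2ccccc2)cc(OCc2ccccc2)c1OCc1ccccc1 | intermediate
14 | (E)-3-[(2R,3R)-3-(3,4-dihydroxy-5-methoxyphenyl)-2-(hydroxymethyl)-8-methoxy-2,3-dihydro-1,4-benzodioxin-6-yl]prop-2-enal (CNP0103768.1) | COc1cc([C@H]2Oc3cc(/C=C/C=O)cc(OC)c3O[C@@H]2CO)cc(O)c1O | target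

## Step count and least certain steps

Total step count: 9. Longest linear sequence: 8 steps (steps 1, 2, 3, 4, 5, 7, 8 and 9); step 6 is a one-step branch that joins at step 7.

Step 7 (key step). The most likely failures are a slow or unselective epoxide opening by the hindered, weakly nucleophilic ortho-bromo phenoxide (partial attack at C8, or partial ionisation at C7 with loss of stereospecificity at higher temperature) and an incomplete ring closure at the doubly ortho-substituted C4'–Br carbon, with slow degradation of the aldehyde under hot carbonate. The fallback gives up the domino and runs the two bond formations as separate, individually optimised operations. It sets out from 8 and 10, which are combined with K2CO3 in DMF at the lowest workable temperature without copper, and the ring-opened bromo alcohol 11 is isolated. The ring is then closed by a Buchwald–Hartwig-type intramolecular etherification (Pd(OAc)2 with a bulky di-tert-butyl biaryl phosphine, Cs2CO3, toluene, 80 °C), in which oxidative addition of zerovalent palladium into the C–Br bond replaces SNAr or copper activation. The route is rejoined at 12. This fallback makes no compound outside the list (F0).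

Step 5. The risks are insufficient face selection on this particular Z-alkene, leakage to the trans-epoxide through rotation in the radical-type intermediate (favoured by the electron-rich aryl group), and opening of the labile epoxide on isolation. The fallback replaces oxygen transfer from a (salen)MnCl-derived oxidant with a hydroxyl-directed, concerted epoxidation that cannot change the alkene geometry. It sets out from 3, which is deprotonated with n-BuLi and treated with paraformaldehyde to give 3-[3,4-bis(benzyloxy)-5-methoxyphenyl]prop-2-yn-1-ol F1. Semihydrogenation as in step 4 gives (Z)-3-[3,4-bis(benzyloxy)-5-methoxyphenyl]prop-2-en-1-ol F2. Sharpless epoxidation (Ti(OiPr)4, D-(−)-diethyl tartrate, tert-butyl hydroperoxide, 4 Å molecular sieves, CH2Cl2, −20 °C) should give [(2R,3S)-3-[3,4-bis(benzyloxy)-5-methoxyphenyl]oxiran-2-yl]methanol F3, the D-tartrate being the one predicted by the usual mnemonic to place C8 in the R configuration. O-Benzylation (NaH, BnBr, THF, 0 °C) rejoins the route at 8.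

Step 8. The risk is over-homologation, because the enal formed is itself an aldehyde and the starting aryl aldehyde is electron-rich and therefore slow, so product and substrate may compete for the ylide. The fallback builds the enal through oxidation levels that cannot react twice. It sets out from 12. A Horner–Wadsworth–Emmons reaction with triethyl phosphonoacetate and NaH in THF should give ethyl (E)-3-{(2R,3R)-3-[3,4-bis(benzyloxy)-5-methoxyphenyl]-2-[(benzyloxy)methyl]-8-methoxy-2,3-dihydro-1,4-benzodioxin-6-yl}prop-2-enoate F4. Reduction with i-Bu2AlH in CH2Cl2 at −78 °C gives (E)-3-{(2R,3R)-3-[3,4-bis(benzyloxy)-5-methoxyphenyl]-2-[(benzyloxy)methyl]-8-methoxy-2,3-dihydro-1,4-benzodioxin-6-yl}prop-2-en-1-ol F5. Allylic oxidation with MnO2 in CH2Cl2 rejoins the route at 13.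

Step 9. The risks are Lewis-acid ionisation of the C7–O5' bond (epimerisation at C7, or capture of the cation by the scavenger), addition of HCl to the enal, and sluggish cleavage of the primary benzyl ether at the temperature that protects the other groups. The fallback removes the benzyl groups before the alkene exists and without Lewis acid. It sets out from 12, which is hydrogenolysed (H2, Pd/C, EtOAc, rt, stopped when debenzylation is complete) to (2R,3R)-3-(3,4-dihydroxy-5-methoxyphenyl)-2-(hydroxymethyl)-8-methoxy-2,3-dihydro-1,4-benzodioxine-6-carbaldehyde F6. The Wittig reaction of step 8 (Ph3P=CHCHO, THF or toluene, 60–80 °C) is then run on this unprotected aldehyde, the stabilised ylide being too weakly basic to deprotonate the catechol, and the route is rejoined directly at 14.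

## Further compounds

F0 | step 7 | none | none
F1 | step 5 | 3-[3,4-bis(benzyloxy)-5-methoxyphenyl]prop-2-yn-1-ol | COc1cc(C#CCO)cc(OCc2ccccc2)c1OCc1ccccc1
F2 | step 5 | (Z)-3-[3,4-bis(benzyloxy)-5-methoxyphenyl]prop-2-en-1-ol | COc1cc(/C=C\CO)cc(OCc2ccccc2)c1OCc1ccccc1
F3 | step 5 | [(2R,3S)-3-[3,4-bis(benzyloxy)-5-methoxyphenyl]oxiran-2-yl]methanol | COc1cc([C@@H]2O[C@@H]2CO)cc(OCc2ccccc2)c1OCc1ccccc1
F4 | step 8 | ethyl (E)-3-{(2R,3R)-3-[3,4-bis(benzyloxy)-5-methoxyphenyl]-2-[(benzyloxy)methyl]-8-methoxy-2,3-dihydro-1,4-benzodioxin-6-yl}prop-2-enoate | COc1cc([C@H]2Oc3cc(/C=C/C(=O)OCC)cc(OC)c3O[C@@H]2COCc2ccccc2)cc(OCc2ccccc2)c1OCc1ccccc1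
F5 | step 8 | (E)-3-{(2R,3R)-3-[3,4-bis(benzyloxy)-5-methoxyphenyl]-2-[(benzyloxy)methyl]-8-methoxy-2,3-dihydro-1,4-benzodioxin-6-yl}prop-2-en-1-ol | COc1cc([C@H]2Oc3cc(/C=C/CO)cc(OC)c3O[C@@H]2COCc2ccccc2)cc(OCc2ccccc2)c1OCc1ccccc1
F6 | step 9 | (2R,3R)-3-(3,4-dihydroxy-5-methoxyphenyl)-2-(hydroxymethyl)-8-methoxy-2,3-dihydro-1,4-benzodioxine-6-carbaldehyde | COc1cc([C@H]2Oc3cc(C=O)cc(OC)c3O[C@@H]2CO)cc(O)c1O
A1 | alternative 1 | (4S,5S)-4,5-dicyclohexyl-1,3,2-dioxaborolane bearing on boron the (1R,2S)-3-(benzyloxy)-2-[2-bromo-4-(1,3-dioxolan-2-yl)-6-methoxyphenoxy]-1-[3-methoxy-4,5-bis(methoxymethoxy)phenyl]propyl group | COCOc1cc([C@@H](B2O[C@@H](C3CCCCC3)[C@H](C3CCCCC3)O2)[C@H](Oc2c(Br)cc(C3OCCO3)cc2OC)COCc2ccccc2)cc(OC)c1OCOC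
A2 | alternative 1 | (4S,5S)-2-{(1S)-2-(benzyloxy)-1-[2-bromo-4-(1,3-dioxolan-2-yl)-6-methoxyphenoxy]ethyl}-4,5-dicyclohexyl-1,3,2-dioxaborolane | COc1cc(C2OCCO2)cc(Br)c1O[C@H](COCc1ccccc1)B1O[C@@H](C2CCCCC2)[C@H](C2CCCCC2)O1
A3 | alternative 1 | [3-methoxy-4,5-bis(methoxymethoxy)phenyl]magnesium bromide | COCOc1cc([Mg]Br)cc(OC)c1OCOC
A4 | alternative 1 | dichloromethyllithium | [Li]C(Cl)Cl
A5 | alternative 2 | 2-ethyl 6-methyl (2S,3R)-3-[3,4-bis(benzyloxy)-5-methoxyphenyl]-8-methoxy-2,3-dihydro-1,4-benzodioxine-2,6-dicarboxylate (trans) | COc1cc([C@H]2Oc3cc(C(=O)OC)cc(OC)c3O[C@@H]2C(=O)OCC)cc(OCc2ccccc2)c1OCc1ccccc1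
A6 | alternative 2 | methyl 2-[3,4-bis(benzyloxy)-5-methoxyphenyl]-7-methoxy-1,3-benzodioxole-5-carboxylate (racemic at the acetal carbon) | COC(=O)c1cc(OC)c2OC(c3cc(OC)c(OCc4ccccc4)c(OCc4ccccc4)c3)Oc2c1
A7 | alternative 2 | ethyl diazoacetate | CCOC(=O)C=[N+]=[N-]
A8 | alternative 3 | (2R,3R)-3-[3,4-bis(benzyloxy)-5-methoxyphenyl]-2-(hydroxymethyl)-8-methoxy-2,3-dihydro-1,4-benzodioxine-6-carbaldehyde | COc1cc([C@H]2Oc3cc(C=O)cc(OC)c3O[C@@H]2CO)cc(OCc2ccccc2)c1OCc1ccccc1
A9 | alternative 3 | 3-{(R)-[3,4-bis(benzyloxy)-5-methoxyphenyl][(2S)-oxiran-2-yl]methoxy}-4-hydroxy-5-methoxybenzaldehyde | COc1cc([C@@H](Oc2cc(C=O)cc(OC)c2O)[C@@H]2CO2)cc(OCc2ccccc2)c1OCc1ccccc1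
A10 | alternative 3 | [(2S,3S)-3-[3,4-bis(benzyloxy)-5-methoxyphenyl]oxiran-2-yl]methanol | COc1cc([C@@H]2O[C@H]2CO)cc(OCc2ccccc2)c1OCc1ccccc1
A11 | alternative 3 | 4-(allyloxy)-3-hydroxy-5-methoxybenzaldehyde | COc1cc(C=O)cc(O)c1OCC=C
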